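**Retrosynthetic overview** (core numbered as a 1H-isochromene: C1, O2, C3, C4, C4a, C5–C8, C8a; ring A = carbocycle, ring B = pyran)

1. Entonaemin A ⇐ global deprotection (two aryl allyl ethers, one tertiary Et3Si ether, one primary tBuMe2Si ether) of the fully assembled bicyclic ester.
2. Ring B is closed last by disconnecting C4–C4a and C1–O2: a formal [3+3] union of the kinetic enolate of (E)-5-silyloxypent-3-en-2-one (O2, C3, C4 and the whole side chain) with a ring A 3-chloro-2-(acetoxymethyl)cyclohex-2-enone that already carries C6, C7 and the orsellinate; chloride and acetate are expelled in the same operation.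
3. Enabling feature: in ring A, C8a is α to the C8 ketone, bears the pyran methylene C1 and is doubly bonded to C4a, so C1–C8a=C4a is a 2-acylallyl unit that can be made electrophilic at both ends. O2–C3=C4 of ring B is the enol of a methyl ketone, and the product chromophore O2–C3=C4–C4a=C8a–C8=O is the ring-closed valence tautomer of a 1-oxatriene.
4. The ring A partner ⇐ 1,3-dione (aminomethylenation at C8a, chlorination at C4a, reduction and acetylation of C1) ⇐ monoester of a cis-diol ⇐ dihydroxylation of (R)-5-acetoxy-2-methylcyclohex-2-enone ⇐ (R)-carvone; the carvone stereocentre steers the osmylation and is then erased as the C4a carbonyl.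
5. Order of ring formation: ring A comes from the chiral pool, the arene is attached as the ester, ring B is formed in the key step.

Key step: step 13

Remark: the 1,3-dione of step 9 is written as the diketone although it is expected to exist mainly as an enol; orsellinic acid is taken as a purchasable starting material.

**Step 1**
Reactants: 1 (R)-(−)-carvone
Product: 4 (1R)-4-methyl-5-oxocyclohex-3-en-1-yl acetate, via methoxy hydroperoxide 2 (not isolated), via peracetate 3 (not isolated)
Conditions: O3, CH2Cl2/MeOH, −78 °C; then Ac2O, Et3N, DMAP (cat.), −78 °C → rt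
Reagents that add atoms: ozone [O-][O+]=O; methanol CO
Why: ozone cleaves the electron-rich 1,1-disubstituted alkene in preference to the enone, methanol traps the carbonyl oxide, and acylation of the hydroperoxide triggers a Criegee rearrangement in which the ring carbon migrates to oxygen with retention, so the carvone stereocentre becomes the (R)-configured C–O centre.

**Step 2**
Reactants: 4 (1R)-4-methyl-5-oxocyclohex-3-en-1-yl acetate
Product: 5 (1R,3R,4R)-3,4-dihydroxy-4-methyl-5-oxocyclohexyl acetate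
Conditions: K2OsO2(OH)4 (cat.), N-methylmorpholine N-oxide, citric acid, tBuOH/H2O, rt
Reagents that add atoms: N-methylmorpholine N-oxide C[N+]1([O-])CCOCC1; water O
Why: Upjohn-type syn-dihydroxylation, buffered with citric acid to speed turnover on the electron-poor alkene and keep the β-acetoxy ketone away from base; the oxidant should add to the face of the half-chair opposite the acetoxy group, which sets the two new centres (future C6 and C7) cis to each other and trans to the acetate.

**Step 3**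
Reactants: 6 orsellinic acid
Product: 7 allyl 2,4-bis(allyloxy)-6-methylbenzoate
Conditions: allyl bromide, K2CO3, DMF, rt → 50 °C
Reagents that add atoms: allyl bromide C=CCBr
Why: Williamson alkylation of the carboxylate and of both phenoxides.

**Step 4**
Reactants: 7 allyl 2,4-bis(allyloxy)-6-methylbenzoate
Product: 8 2,4-bis(allyloxy)-6-methylbenzoic acid
Conditions: KOH, MeOH/H2O, reflux; then aq. HCl to pH 2
Reagents that add atoms: potassium hydroxide [K+].[OH-]
Why: saponification of the allyl ester, to which the aryl allyl ethers are inert.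

**Step 5**
Reactants: 8 2,4-bis(allyloxy)-6-methylbenzoic acid
Product: 9 2,4-bis(allyloxy)-6-methylbenzoyl chloride
Conditions: (COCl)2, DMF (cat.), CH2Cl2, 0 °C → rt
Reagents that add atoms: oxalyl chloride ClC(=O)C(Cl)=O
Why: acid chloride formation through the chloroiminium species generated from catalytic DMF.

**Step 6**
Reactants: 5 (1R,3R,4R)-3,4-dihydroxy-4-methyl-5-oxocyclohexyl acetate; 9 2,4-bis(allyloxy)-6-methylbenzoyl chloride
Product: 10 (1R,2R,5R)-5-acetoxy-2-hydroxy-2-methyl-3-oxocyclohexyl 2,4-bis(allyloxy)-6-methylbenzoate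
Conditions: pyridine, DMAP (cat.), CH2Cl2, 0 °C → rt
Reagents that add atoms: none
Why: DMAP-catalysed nucleophilic acyl substitution in which only the secondary hydroxyl should react, the tertiary one being too hindered, and no stereocentre is touched.

**Step 7**
Reactants: 10 (1R,2R,5R)-5-acetoxy-2-hydroxy-2-methyl-3-oxocyclohexyl 2,4-bis(allyloxy)-6-methylbenzoate
Product: 11 (1R,2R,5R)-5-acetoxy-2-methyl-3-oxo-2-(triethylsilyloxy)cyclohexyl 2,4-bis(allyloxy)-6-methylbenzoate
Conditions: Et3SiOTf, 2,6-lutidine, CH2Cl2, −78 → 0 °C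
Reagents that add atoms: triethylsilyl trifluoromethanesulfonate CC[Si](CC)(CC)OS(=O)(=O)C(F)(F)F
Why: silylation of the tertiary α-ketol hydroxyl with a reactive silyl triflate and a hindered base, which removes the only acidic O–H before the base-mediated steps.

**Step 8**
Reactants: 11 (1R,2R,5R)-5-acetoxy-2-methyl-3-oxo-2-(triethylsilyloxy)cyclohexyl 2,4-bis(allyloxy)-6-methylbenzoate
Product: 12 (1R,2R,5R)-5-hydroxy-2-methyl-3-oxo-2-(triethylsilyloxy)cyclohexyl 2,4-bis(allyloxy)-6-methylbenzoate
Conditions: K2CO3, MeOH, 0 °C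
Reagents that add atoms: none
Why: methanolysis (transesterification) of the unhindered secondary acetate at 0 °C, where it should outrun E1cB loss of acetate from the β-acetoxy ketone, while the 2,6-disubstituted benzoate, the aryl allyl ethers and the tertiary silyl ether should not react.

**Step 9**
Reactants: 12 (1R,2R,5R)-5-hydroxy-2-methyl-3-oxo-2-(triethylsilyloxy)cyclohexyl 2,4-bis(allyloxy)-6-methylbenzoate
Product: 13 (1R,2R)-2-methyl-3,5-dioxo-2-(triethylsilyloxy)cyclohexyl 2,4-bis(allyloxy)-6-methylbenzoate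
Conditions: Dess–Martin periodinane, pyridine, CH2Cl2, 0 °C → rt
Reagents that add atoms: none
Why: Dess–Martin oxidation of the β-hydroxy ketone to the 1,3-dione, which erases the auxiliary stereocentre inherited from carvone and gives C4a its carbonyl oxidation level.

**Step 10**
Reactants: 13 (1R,2R)-2-methyl-3,5-dioxo-2-(triethylsilyloxy)cyclohexyl 2,4-bis(allyloxy)-6-methylbenzoate
Product: 16 (1R,6R)-3-chloro-4-formyl-6-methyl-5-oxo-6-(triethylsilyloxy)cyclohex-3-en-1-yl 2,4-bis(allyloxy)-6-methylbenzoate, via enaminodione 14 (not isolated), via chloroiminium chloride 15 (not isolated)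
Conditions: Me2NCH(OMe)2, toluene, rt, then evaporation; (COCl)2, CH2Cl2, −20 → 0 °C; then ice-water
Reagents that add atoms: N,N-dimethylformamide dimethyl acetal COC(OC)N(C)C; oxalyl chloride ClC(=O)C(Cl)=O; water O
Why: condensation at the acidic C8a methylene gives the vinylogous amide, oxalyl chloride should acylate the carbonyl oxygen remote from the quaternary C7 so that chloride enters at C4a (Vilsmeier–Haack–Arnold type β-chlorovinyl iminium salt, the usual regiochemistry of 4,4-disubstituted cyclohexane-1,3-diones), and hydrolysis releases the aldehyde that becomes C1.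

**Step 11**
Reactants: 16 (1R,6R)-3-chloro-4-formyl-6-methyl-5-oxo-6-(triethylsilyloxy)cyclohex-3-en-1-yl 2,4-bis(allyloxy)-6-methylbenzoate
Product: 18 (1R,6R)-4-(acetoxymethyl)-3-chloro-6-methyl-5-oxo-6-(triethylsilyloxy)cyclohex-3-en-1-yl 2,4-bis(allyloxy)-6-methylbenzoate, via allylic alcohol 17 (not isolated)
Conditions: NaBH(OAc)3, AcOH, CH2Cl2, 0 °C → rt; then Ac2O, pyridine, DMAP (cat.), 0 °C
Reagents that add atoms: acetic anhydride CC(=O)OC(C)=O
Why: NaBH(OAc)3 reduces the aldehyde but not the hindered cross-conjugated ketone, the vinyl chloride or the aryl ester, and acetylation in the same flask gives an allylic acetate of the Morita–Baylis–Hillman type.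

**Step 12**
Reactants: 19 1-(triphenylphosphoranylidene)propan-2-one; 20 (tert-butyldimethylsilyloxy)acetaldehyde
Product: 21 (3E)-5-(tert-butyldimethylsilyloxy)pent-3-en-2-one
Conditions: CH2Cl2, rt
Reagents that add atoms: none
Why: Wittig olefination with a stabilised acyl ylide, which should give the (E)-enone.

**Step 13**
Reactants: 21 (3E)-5-(tert-butyldimethylsilyloxy)pent-3-en-2-one; 18 (1R,6R)-4-(acetoxymethyl)-3-chloro-6-methyl-5-oxo-6-(triethylsilyloxy)cyclohex-3-en-1-yl 2,4-bis(allyloxy)-6-methylbenzoate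
Product: 25 (6R,7R)-3-[(1E)-3-(tert-butyldimethylsilyloxy)prop-1-en-1-yl]-7-methyl-8-oxo-7-(triethylsilyloxy)-5,6,7,8-tetrahydro-1H-isochromen-6-yl 2,4-bis(allyloxy)-6-methylbenzoate, via lithium enolate 22 (not isolated), via enedione 23 (not isolated), via 1-oxatriene 24 (not isolated)
Conditions: LiN(iPr)2 (1.05 equiv), THF, −78 °C, slow addition of 21; then 18, −78 °C; then LiN(SiMe3)2 (1.0 equiv), −78 → 0 °C; pH 7 buffer
Reagents that add atoms: none
Why: Proposed new method: the kinetic lithium enolate 22 acts as a C,O-1,3-dinucleophile toward the 1,3-bis-electrophile 18: its carbon adds to C4a, the only conjugate position, and chloride leaves (addition–elimination) to make the C4–C4a bond of enedione 23, whose doubly activated C4–H is removed by LiN(SiMe3)2 so that the dienolate expels acetate from C1 (vinylogous E1cB, as with Morita–Baylis–Hillman acetates) to give 1-oxatriene 24, and a thermal disrotatory 6π-oxa-electrocyclisation then makes the C1–O2 bond. The closest known reaction types are the formal oxa-[3+3] annulation of 1,3-dicarbonyl compounds with enals (Knoevenagel condensation followed by oxa-6π closure) and the addition–elimination of ketone enolates to 3-chlorocyclohex-2-enones; new here is a plain ketone enolate as the C–C–O partner of an α-(acyloxymethyl)-β-chloro enone. The pyran ring is closed by the 6π-electrocyclisation of the oxatriene with C3 cis to C8a (a 6-exo-tet O-alkylation of the dienolate would give the same product, and a wrong C4=C4a geometry can be corrected through reversible acetate addition at C1), driven by return of the C4a=C8a enone and the push–pull system O2–C3=C4–C4a=C8a–C8=O. No stereocentre is formed and the existing ones are safe, because C7 is quaternary and C6 is not enolisable. The step needs attack through carbon at C4a and ring closure through oxygen at C1: the soft β-chloro enone carbon favours C-attack of the lithium enolate in THF, acetate is a poor leaving group for direct substitution at C1 but a good one once the dienolate is formed, and closure through C4 would give a cyclobutene. Kinetic deprotonation of the methyl group of 21 with LiN(iPr)2 at −78 °C secures the cross-conjugated enolate, and using one equivalent of each base limits γ-deprotonation at C5 and loss of the C6 benzoate.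

**Step 14**
Reactants: 25 (6R,7R)-3-[(1E)-3-(tert-butyldimethylsilyloxy)prop-1-en-1-yl]-7-methyl-8-oxo-7-(triethylsilyloxy)-5,6,7,8-tetrahydro-1H-isochromen-6-yl 2,4-bis(allyloxy)-6-methylbenzoate
Product: 26 (6R,7R)-3-[(1E)-3-(tert-butyldimethylsilyloxy)prop-1-en-1-yl]-7-methyl-8-oxo-7-(triethylsilyloxy)-5,6,7,8-tetrahydro-1H-isochromen-6-yl 2,4-dihydroxy-6-methylbenzoate
Conditions: Pd(PPh3)4 (cat.), morpholine, THF, rt
Reagents that add atoms: none
Why: Tsuji–Trost deallylation, in which zerovalent palladium ionises only the aryl allyl ethers (phenoxide leaving groups) and morpholine traps the allyl unit, while the silyl ethers, the ester and the pyran C1–O2 bond (a ketone enolate would have to leave) should stay intact.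

**Step 15**
Reactants: 26 (6R,7R)-3-[(1E)-3-(tert-butyldimethylsilyloxy)prop-1-en-1-yl]-7-methyl-8-oxo-7-(triethylsilyloxy)-5,6,7,8-tetrahydro-1H-isochromen-6-yl 2,4-dihydroxy-6-methylbenzoate
Product: 27 Entonaemin A
Conditions: HF·pyridine, pyridine, THF, 0 °C → rt
Reagents that add atoms: none
Why: fluoride-mediated cleavage of both silyl ethers under pyridine-buffered conditions, chosen to spare the dienol ether and to avoid base-induced acyl migration from the C6 to the C7 oxygen.

**Compound list**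

1 | (R)-(−)-carvone, (5R)-2-methyl-5-(prop-1-en-2-yl)cyclohex-2-en-1-one | CC1=CC[C@H](CC1=O)C(C)=C | starting material
2 | (5R)-5-(1-hydroperoxy-1-methoxyethyl)-2-methylcyclohex-2-en-1-one (epimers at the peroxyketal carbon) | CC1=CC[C@H](CC1=O)C(C)(OC)OO | intermediate
3 | 1-methoxy-1-[(1R)-4-methyl-5-oxocyclohex-3-en-1-yl]ethyl ethaneperoxoate | CC1=CC[C@H](CC1=O)C(C)(OC)OOC(C)=O | intermediate
4 | (1R)-4-methyl-5-oxocyclohex-3-en-1-yl acetate | CC1=CC[C@H](CC1=O)OC(C)=O | intermediate
5 | (1R,3R,4R)-3,4-dihydroxy-4-methyl-5-oxocyclohexyl acetate | O[C@@H]1C[C@@H](OC(C)=O)CC(=O)[C@]1(C)O | intermediate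
6 | orsellinic acid, 2,4-dihydroxy-6-methylbenzoic acid | Cc1cc(O)cc(O)c1C(=O)O | starting material
7 | allyl 2,4-bis(allyloxy)-6-methylbenzoate | Cc1cc(OCC=C)cc(OCC=C)c1C(=O)OCC=C | intermediate
8 | 2,4-bis(allyloxy)-6-methylbenzoic acid | Cc1cc(OCC=C)cc(OCC=C)c1C(=O)O | intermediate
9 | 2,4-bis(allyloxy)-6-methylbenzoyl chloride | Cc1cc(OCC=C)cc(OCC=C)c1C(=O)Cl | intermediate
10 | (1R,2R,5R)-5-acetoxy-2-hydroxy-2-methyl-3-oxocyclohexyl 2,4-bis(allyloxy)-6-methylbenzoate | Cc1cc(OCC=C)cc(OCC=C)c1C(=O)O[C@@H]1C[C@@H](OC(C)=O)CC(=O)[C@]1(C)O | intermediate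
11 | (1R,2R,5R)-5-acetoxy-2-methyl-3-oxo-2-(triethylsilyloxy)cyclohexyl 2,4-bis(allyloxy)-6-methylbenzoate | Cc1cc(OCC=C)cc(OCC=C)c1C(=O)O[C@@H]1C[C@@H](OC(C)=O)CC(=O)[C@]1(C)O[Si](CC)(CC)CC | intermediate
12 | (1R,2R,5R)-5-hydroxy-2-methyl-3-oxo-2-(triethylsilyloxy)cyclohexyl 2,4-bis(allyloxy)-6-methylbenzoate | Cc1cc(OCC=C)cc(OCC=C)c1C(=O)O[C@@H]1C[C@@H](O)CC(=O)[C@]1(C)O[Si](CC)(CC)CC | intermediate
13 | (1R,2R)-2-methyl-3,5-dioxo-2-(triethylsilyloxy)cyclohexyl 2,4-bis(allyloxy)-6-methylbenzoate | Cc1cc(OCC=C)cc(OCC=C)c1C(=O)O[C@@H]1CC(=O)CC(=O)[C@]1(C)O[Si](CC)(CC)CC | intermediate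
14 | (1R,2R)-4-[(dimethylamino)methylidene]-2-methyl-3,5-dioxo-2-(triethylsilyloxy)cyclohexyl 2,4-bis(allyloxy)-6-methylbenzoate | Cc1cc(OCC=C)cc(OCC=C)c1C(=O)O[C@@H]1CC(=O)C(=CN(C)C)C(=O)[C@]1(C)O[Si](CC)(CC)CC | intermediate
15 | N-[[(4R,5R)-4-[2,4-bis(allyloxy)-6-methylbenzoyl]oxy-2-chloro-5-methyl-6-oxo-5-(triethylsilyloxy)cyclohex-1-en-1-yl]methylidene]-N-methylmethanaminium chloride | Cc1cc(OCC=C)cc(OCC=C)c1C(=O)O[C@@H]1CC(Cl)=C(C=[N+](C)C)C(=O)[C@]1(C)O[Si](CC)(CC)CC.[Cl-] | intermediate
16 | (1R,6R)-3-chloro-4-formyl-6-methyl-5-oxo-6-(triethylsilyloxy)cyclohex-3-en-1-yl 2,4-bis(allyloxy)-6-methylbenzoate | Cc1cc(OCC=C)cc(OCC=C)c1C(=O)O[C@@H]1CC(Cl)=C(C=O)C(=O)[C@]1(C)O[Si](CC)(CC)CC | intermediate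
17 | (1R,6R)-3-chloro-4-(hydroxymethyl)-6-methyl-5-oxo-6-(triethylsilyloxy)cyclohex-3-en-1-yl 2,4-bis(allyloxy)-6-methylbenzoate | Cc1cc(OCC=C)cc(OCC=C)c1C(=O)O[C@@H]1CC(Cl)=C(CO)C(=O)[C@]1(C)O[Si](CC)(CC)CC | intermediate
18 | (1R,6R)-4-(acetoxymethyl)-3-chloro-6-methyl-5-oxo-6-(triethylsilyloxy)cyclohex-3-en-1-yl 2,4-bis(allyloxy)-6-methylbenzoate | Cc1cc(OCC=C)cc(OCC=C)c1C(=O)O[C@@H]1CC(Cl)=C(COC(C)=O)C(=O)[C@]1(C)O[Si](CC)(CC)CC | intermediate
19 | 1-(triphenylphosphoranylidene)propan-2-one | CC(=O)C=P(c1ccccc1)(c1ccccc1)c1ccccc1 | starting material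
20 | (tert-butyldimethylsilyloxy)acetaldehyde | O=CCO[Si](C)(C)C(C)(C)C | starting material
21 | (3E)-5-(tert-butyldimethylsilyloxy)pent-3-en-2-one | CC(=O)/C=C/CO[Si](C)(C)C(C)(C)C | intermediate
22 | lithium (3E)-5-(tert-butyldimethylsilyloxy)penta-1,3-dien-2-olate | C=C(O[Li])/C=C/CO[Si](C)(C)C(C)(C)C | intermediate
23 | (1R,6R)-4-(acetoxymethyl)-3-[(3E)-5-(tert-butyldimethylsilyloxy)-2-oxopent-3-en-1-yl]-6-methyl-5-oxo-6-(triethylsilyloxy)cyclohex-3-en-1-yl 2,4-bis(allyloxy)-6-methylbenzoate | Cc1cc(OCC=C)cc(OCC=C)c1C(=O)O[C@@H]1CC(CC(=O)/C=C/CO[Si](C)(C)C(C)(C)C)=C(COC(C)=O)C(=O)[C@]1(C)O[Si](CC)(CC)CC | intermediate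
24 | (1R,2R,5Z)-5-[(3E)-5-(tert-butyldimethylsilyloxy)-2-oxopent-3-en-1-ylidene]-2-methyl-4-methylidene-3-oxo-2-(triethylsilyloxy)cyclohexyl 2,4-bis(allyloxy)-6-methylbenzoate | Cc1cc(OCC=C)cc(OCC=C)c1C(=O)O[C@@H]1C/C(=C/C(=O)/C=C/CO[Si](C)(C)C(C)(C)C)C(=C)C(=O)[C@]1(C)O[Si](CC)(CC)CC | intermediate
25 | (6R,7R)-3-[(1E)-3-(tert-butyldimethylsilyloxy)prop-1-en-1-yl]-7-methyl-8-oxo-7-(triethylsilyloxy)-5,6,7,8-tetrahydro-1H-isochromen-6-yl 2,4-bis(allyloxy)-6-methylbenzoate | Cc1cc(OCC=C)cc(OCC=C)c1C(=O)O[C@@H]1CC2=C(COC(/C=C/CO[Si](C)(C)C(C)(C)C)=C2)C(=O)[C@]1(C)O[Si](CC)(CC)CC | intermediate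
26 | (6R,7R)-3-[(1E)-3-(tert-butyldimethylsilyloxy)prop-1-en-1-yl]-7-methyl-8-oxo-7-(triethylsilyloxy)-5,6,7,8-tetrahydro-1H-isochromen-6-yl 2,4-dihydroxy-6-methylbenzoate | Cc1cc(O)cc(O)c1C(=O)O[C@@H]1CC2=C(COC(/C=C/CO[Si](C)(C)C(C)(C)C)=C2)C(=O)[C@]1(C)O[Si](CC)(CC)CC | intermediate
27 | Entonaemin A, (6R,7R)-7-hydroxy-3-[(1E)-3-hydroxyprop-1-en-1-yl]-7-methyl-8-oxo-5,6,7,8-tetrahydro-1H-isochromen-6-yl 2,4-dihydroxy-6-methylbenzoate | Cc1cc(O)cc(O)c1C(=O)O[C@@H]1CC2=C(COC(/C=C/CO)=C2)C(=O)[C@]1(C)O | target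

**Total step count:** 15
**Longest linear sequence:** 12 steps (steps 3, 4, 5, 6, 7, 8, 9, 10, 11, 13, 14, 15), running from orsellinic acid 6 to Entonaemin A 27

**Steps most likely to fail**

Step 13 (proposed new method). Conjugate addition at the fully substituted C4a may be slower than proton transfer from C5 of 18, which would be followed by loss of the C6 benzoate. It may also be slower than acyl transfer from the acetate. Later in the cascade, the dienolate may not release acetate, or the oxatriene may be captured at C1 by a second enolate before it cyclises. The fallback uses known reaction types only, sets out from alcohol 17 (isolated after the reduction of step 11) and ketone 21, and returns to the route at 25. Alcohol 17 is silylated (Me3SiCl, imidazole, CH2Cl2) to the trimethylsilyl ether F1. F1 is added to two equivalents of enolate 22 (THF, −78 → −40 °C, the second equivalent serving as base) in a plain addition–elimination of a ketone enolate to a 3-chlorocyclohex-2-enone, which should give the enedione F2. PPTS in MeOH at 0 °C cleaves the primary trimethylsilyl ether to the hydroxy enedione F3. PPTS in benzene over 4 Å molecular sieves then closes F3 to the hemiketal and dehydrates it (acid-catalysed cyclodehydration of a δ-hydroxy ketone to a 1H-isochromene) to 25. In this variant the ring oxygen is supplied by the C1 hydroxyl.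

Step 10. The chloroiminium stage may go astray in three ways: O-activation at the hindered C8 carbonyl, electrophilic attack of the iminium species on the electron-rich bis(allyloxy)arene, or loss of the tertiary silyl ether and of the C6 benzoate when acid is released on hydrolysis. The fallback brings in C1 at the thioether level under neutral conditions, sets out from dione 13 and returns at aldehyde 16. Dione 13, aqueous formaldehyde and thiophenol (L-proline cat., CH2Cl2/EtOH, rt; Knoevenagel condensation then thia-Michael addition) should give the sulfide F4. (COCl)2 with catalytic DMF in CH2Cl2 at 0 °C converts the less hindered enol terminus into the β-chloro enone F5. N-Chlorosuccinimide in CH2Cl2 gives the α-chloro sulfide F6, and hydrolysis with CuO and CuCl2 in aqueous acetone releases aldehyde 16.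

Step 6. Acylation of the hindered C6 hydroxyl (next to the tertiary carbinol) by the doubly ortho-substituted aroyl chloride may be slower than amine-induced β-elimination of the C4a acetate (E1cB to the enone). The fallback acylates under neutral photochemical conditions through a quinoketene, sets out from orsellinic acid 6 and diol 5, and returns at 10. Acid 6 with acetone, (CF3CO)2O and CF3CO2H gives the benzodioxinone F7, and allyl bromide with K2CO3 in acetone gives its allyl ether F8. Irradiation of F8 at 300 nm with 5 in CH2Cl2 expels acetone and generates the quinoketene F9, which the secondary hydroxyl of 5 should capture to give the salicylate F10. Neutral Tsuji–Trost etherification of the hydrogen-bonded phenol of F10 (allyl methyl carbonate, Pd(PPh3)4 cat., THF) gives 10.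

**Further compounds**

F1 | step 13 | (1R,6R)-3-chloro-6-methyl-5-oxo-6-(triethylsilyloxy)-4-[(trimethylsilyloxy)methyl]cyclohex-3-en-1-yl 2,4-bis(allyloxy)-6-methylbenzoate | Cc1cc(OCC=C)cc(OCC=C)c1C(=O)O[C@@H]1CC(Cl)=C(CO[Si](C)(C)C)C(=O)[C@]1(C)O[Si](CC)(CC)CC
F2 | step 13 | (1R,6R)-3-[(3E)-5-(tert-butyldimethylsilyloxy)-2-oxopent-3-en-1-yl]-6-methyl-5-oxo-6-(triethylsilyloxy)-4-[(trimethylsilyloxy)methyl]cyclohex-3-en-1-yl 2,4-bis(allyloxy)-6-methylbenzoate | Cc1cc(OCC=C)cc(OCC=C)c1C(=O)O[C@@H]1CC(CC(=O)/C=C/CO[Si](C)(C)C(C)(C)C)=C(CO[Si](C)(C)C)C(=O)[C@]1(C)O[Si](CC)(CC)CC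
F3 | step 13 | (1R,6R)-3-[(3E)-5-(tert-butyldimethylsilyloxy)-2-oxopent-3-en-1-yl]-4-(hydroxymethyl)-6-methyl-5-oxo-6-(triethylsilyloxy)cyclohex-3-en-1-yl 2,4-bis(allyloxy)-6-methylbenzoate | Cc1cc(OCC=C)cc(OCC=C)c1C(=O)O[C@@H]1CC(CC(=O)/C=C/CO[Si](C)(C)C(C)(C)C)=C(CO)C(=O)[C@]1(C)O[Si](CC)(CC)CC
F4 | step 10 | (1R,2R)-5-hydroxy-2-methyl-3-oxo-4-[(phenylsulfanyl)methyl]-2-(triethylsilyloxy)cyclohex-4-en-1-yl 2,4-bis(allyloxy)-6-methylbenzoate (enol form) | Cc1cc(OCC=C)cc(OCC=C)c1C(=O)O[C@@H]1CC(O)=C(CSc2ccccc2)C(=O)[C@]1(C)O[Si](CC)(CC)CC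
F5 | step 10 | (1R,6R)-3-chloro-6-methyl-5-oxo-4-[(phenylsulfanyl)methyl]-6-(triethylsilyloxy)cyclohex-3-en-1-yl 2,4-bis(allyloxy)-6-methylbenzoate | Cc1cc(OCC=C)cc(OCC=C)c1C(=O)O[C@@H]1CC(Cl)=C(CSc2ccccc2)C(=O)[C@]1(C)O[Si](CC)(CC)CC
F6 | step 10 | (1R,6R)-3-chloro-4-[chloro(phenylsulfanyl)methyl]-6-methyl-5-oxo-6-(triethylsilyloxy)cyclohex-3-en-1-yl 2,4-bis(allyloxy)-6-methylbenzoate (epimers at the chlorinated carbon) | Cc1cc(OCC=C)cc(OCC=C)c1C(=O)O[C@@H]1CC(Cl)=C(C(Cl)Sc2ccccc2)C(=O)[C@]1(C)O[Si](CC)(CC)CC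
F7 | step 6 | 7-hydroxy-2,2,5-trimethyl-4H-1,3-benzodioxin-4-one | CC1(C)OC(=O)c2c(C)cc(O)cc2O1
F8 | step 6 | 7-(allyloxy)-2,2,5-trimethyl-4H-1,3-benzodioxin-4-one | CC1(C)OC(=O)c2c(C)cc(OCC=C)cc2O1
F9 | step 6 | 3-(allyloxy)-5-methyl-6-(oxomethylidene)cyclohexa-2,4-dien-1-one | CC1=CC(OCC=C)=CC(=O)C1=C=O
F10 | step 6 | (1R,2R,5R)-5-acetoxy-2-hydroxy-2-methyl-3-oxocyclohexyl 4-(allyloxy)-2-hydroxy-6-methylbenzoate | Cc1cc(OCC=C)cc(O)c1C(=O)O[C@@H]1C[C@@H](OC(C)=O)CC(=O)[C@]1(C)O
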